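The numbers in the tables are calculated on assumed constants; scatter was added.

Count what is gone. The flask and the three earlier runs stand here:

| setting | ochre | teal | blue | flask |
|---|---|---|---|---|
| starting material | 18 mM | 74 mM | 37 mM | 37 mM |
| first nucleophile | 1.1 equiv | 1.1 equiv | 1.1 equiv | 1.10 equiv |
| second nucleophile | 1 equiv | 1 equiv | 0.50 equiv | 1.00 equiv |
| remark | run made earlier | run made earlier | run made earlier |  |
| time |  |  |  | 20 h |

- ochre (time / h: target / %, other capture product / %, starting material / %): 3.00: 2.9, 3.5, 67.6; 6.00: 3.0, 5.5, 47.4; 10.0: 2.6, 7.2, 30.4; 12.0: 3.1, 8.5, 24.3; 15.0: 1.8, 8.7, 18.1
- teal (time / h: target / %, other capture product / %, starting material / %): 3.00: 5.3, 8.6, 28.5; 6.00: 3.1, 11.1, 10.8; 10.0: 2.6, 13.2, 3.8; 12.0: 3.2, 12.9, 2.4; 15.0: 2.4, 13.1, 1.2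
- blue (time / h: target / %, other capture product / %, starting material / %): 1.33: 5.7, 1.7, 73.3; 4.00: 4.4, 3.1, 42.5; 8.00: 3.2, 5.2, 22.3; 12.0: 2.6, 6.1, 12.6; 15.0: 3.3, 6.6, 8.0

(each reading ± 0.3 percentage points)

- a species is counted by the starting material in it: one side product B counts as two
- steps thought possible: starting material <-> intermediate; intermediate -> side product A; starting material + target -> side product B; first nucleophile + intermediate -> target; second nucleophile + intermediate -> other capture product; target <-> isomer of the product

* share of target in target plus other capture product at 12 min
* share of target in target plus other capture product at 2.0 h
* share of target in target plus other capture product at 20 h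
* which of target and other capture product there is more of at 20 h

By the steps thought possible, starting material opens to the intermediate, which either nucleophile can catch or which can turn into side product A. Target can then move on to its isomer or, with starting material, to side product B. Other capture product has no step onward, so you can count it, whereas the target reading shows only what has stayed target.

So take the capture ratio, a selectivity factor for these charges. Teal's first reading, at 3.00 h, gives 7.31: starting material lost but not found as other capture product, per other capture product found. Blue has the flask's concentration but a smaller charge of second nucleophile, and scaled to the flask's charge it gives 7.35, though from a small reading of 1.7% with scatter 0.3 percentage points.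

Read at those hours, this ratio counts target and everything made from it, but also side product A, and side product B twice, so it runs high as a count of target made. For the first instants of the flask I carry it over: as a share it gives 88.0%, and my reckoning for the flask at 12 min is a share below that.

In the middle, blue's readings give starting material a half-life of 3.24 h. Blue's target reading falls from 5.7% to 3.2% by 8.00 h while its other capture product keeps rising, so I expect the flask's share to fall through these hours.

For the end I borrow teal, which has a higher concentration than the flask and shows 1.2% of its starting material left at 15.0 h; that last reading gives a share of 15.5%.

The forecast says 72%, 56% and 18%, with other capture product ahead at 20 h, and reads the falling target as “consistent with drain to isomer or side product B”. At 12 min it stands lower than the share from the capture ratio.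

The flask gives 83.2%, 56.5% and 16.3%, with 12.6% of other capture product against 2.46% of target at 20 h.

    starting material ⇌ intermediate (K = 0.00120, k = 0.00220 s⁻¹)
    intermediate → side product A (k = 0.00740 s⁻¹)
    starting material + target → side product B (k = 0.00440 M⁻¹ s⁻¹)
    first nucleophile + intermediate → target (k = 1.00 M⁻¹ s⁻¹)
    second nucleophile + intermediate → other capture product (k = 0.180 M⁻¹ s⁻¹)
    target ⇌ isomer of the product (K = 19.0, k = 4.00 × 10⁻⁴ s⁻¹)

The share from the capture ratio stood 4.8 points higher than the flask's share at 12 min. Now scale the ratio by the charge of first nucleophile for a neighbouring flask holding 2.80 equiv, everything else as in the recipe. It becomes 18.6, which as a share is 94.9%. That neighbour gives 92.7% at 12 min, again a little lower. Its share then falls to 36.9% at 20 h, when it holds 5.60% of other capture product.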